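Ask which number must be known well.

| flask | E | J | temperature | remark | time |
|---|---|---|---|---|---|
| Friday's | 0.23 M | 1.9 mM | 95 °C | run made earlier |  |
| Wednesday's | 0.23 M | 4.8 mM | 110 °C | run made earlier |  |
| Saturday's | 0.23 M | 10 mM | 95 °C | run made earlier |  |
| Tuesday's | 0.16 M | 2.3 mM | 110 °C | run made earlier |  |
| violet | 0.15 M | 10.0 mM | 110 °C |  | 1.0 h |
| blue | 0.23 M | 2.30 mM | 110 °C |  | 1.0 h |

| run | time / min | J / % | L / % | E / % |
|---|---|---|---|---|
| Friday's | 12.0 | 95.8 | 4.2 | 0 |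
| Friday's | 25.0 | 92.4 | 9.2 | 0 |
| Friday's | 40.0 | 87.8 | 13.6 | 0.4 |
| Friday's | 50.0 | 84.6 | 17.9 | 0 |
| Friday's | 60.0 | 80.8 | 20.2 | 1.0 |
| Wednesday's | 6.00 | 93.2 | 10.3 | 0 |
| Wednesday's | 12.0 | 84.6 | 17.8 | 0.1 |
| Wednesday's | 20.0 | 72.6 | 29.0 | 0.3 |
| Wednesday's | 25.0 | 67.1 | 34.6 | 0.2 |
| Wednesday's | 30.0 | 61.7 | 40.4 | 0 |
| Saturday's | 12.0 | 100.4 | 3.5 | 0 |
| Saturday's | 25.0 | 95.7 | 8.8 | 0 |
| Saturday's | 40.0 | 89.8 | 14.3 | 0.3 |
| Saturday's | 50.0 | 87.3 | 18.6 | 0.2 |
| Saturday's | 60.0 | 83.9 | 19.6 | 0 |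
| Tuesday's | 6.00 | 91.4 | 9.5 | 0.4 |
| Tuesday's | 12.0 | 82.4 | 17.3 | 0 |
| Tuesday's | 20.0 | 73.2 | 28.2 | 0.5 |
| Tuesday's | 25.0 | 67.0 | 34.5 | 0 |
| Tuesday's | 30.0 | 61.0 | 40.3 | 0 |

(readings scatter by 0.5 percentage points)



1. which of the two ends with the higher share of J in all that became J or L ("neither" if they lie within 2 percentage points) (violet / blue / neither)
2. share of J in all that became J or L, violet
3. share of J in all that became J or L, blue

The charges come first. Wednesday's flask shows E at 0% by 6.00 min, and from there to 30.0 min its L gains 0.956 of what J loses, so J is passing into L while J + L stays nearly level. Dividing one rate by the other removes time, and the share J/(J + L) divides the total away. At 30.0 min, Tuesday's flask, charged with J at 1.44% of its E charge, reads a share of 60.2%, and Wednesday's, charged with 2.09%, reads 60.4%. Violet's charge of 6.67% and blue's of 1.00% lie outside that span, so the expectation that they shift the totals, not the share, is an extrapolation.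

Temperature comes next: Friday's flask at 95 °C still reads 80.0% at 60.0 min, where Wednesday's at 110 °C read 60.4% already at 30.0 min. Both asked flasks stand at 110 °C, so the number needed is the one read at that temperature.

That number is the fade constant (first-order rate constant), the natural logarithm of (J + L)/J divided by the time. Wednesday's flask gives 0.0168 min⁻¹ and Tuesday's 0.0169 min⁻¹, a gap worth 0.26 percentage points in the answer. My reckoning for both flasks at 1.0 h is 36.5%.

The forecast says neither, with 36.8% for violet and 36.8% for blue, holding that “added J has no visible effect on the rate”. Its figure lies 0.30 points above my reckoning.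

The flasks give neither, with 36.6% in violet and 36.6% in blue.

    J ⇌ L (K = 1000, k = 2.80 × 10⁻⁴ s⁻¹, Ea = 119 kJ mol⁻¹, ΔH = −57.0 kJ mol⁻¹)
    E → J (k = 4.00 × 10⁻⁵ s⁻¹, Ea = 116 kJ mol⁻¹)
    E + J → 2 J (k = 2.10 M⁻¹ s⁻¹, Ea = 54.0 kJ mol⁻¹)
    (constants at 110 °C)

The forecast would fail in a violet flask without the step by which J turns E into J, whose share then reads 53.7%. The fade constant gave 36.5% for these flasks. For blue read at 2.5 h it gives 8.05%, and that flask stands at 8.14%.

All runs are simulated for an exercise.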